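**Strategy.** The cyclohexane is closed between C1, the methyl carbinol carbon, and C2, the bromine-bearing carbon. Both ring atoms carry a heteroatom, so both are traced back to carbonyl carbons of an open-chain 1,6-keto-aldehyde, (3S)-6-oxo-3-isopropenylheptanal, obtained from (−)-limonene oxide. A samarium diiodide ketyl pinacol cyclization joins these two electrophilic carbons by polarity reversal and, in one operation, forms the ring and sets the C1 carbinol relative to C4. The C2 oxygen is then exchanged for equatorial bromine through a vinyl bromide and hydrogen-atom-transfer hydrogenation, and the dienol chain is attached by boron-Wittig olefination and oxidative Heck coupling with (S)-linalool.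

Key step: step 2

Assumption: (−)-limonene 1,2-oxide [(4S), cis/trans mixture] and (S)-(+)-linalool are taken as commercial materials of high enantiomeric purity.

**Step 1**
Reactants: 1 (4S)-limonene 1,2-oxide (cis/trans mixture)
Product: 3 (3S)-6-oxo-3-(prop-1-en-2-yl)heptanal, via trans-diaxial glycol 2 (not isolated)
Conditions: H5IO6, THF/H2O, 0 °C to rt
Reagents that add atoms: water, O
Why: Periodic acid hydrolyses either epoxide diastereomer by trans-diaxial opening to the same glycol and then cleaves it (Malaprade glycol cleavage), leaving the remote stereocenter and the isopropenyl group untouched.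

**Step 2**
Reactants: 3 (3S)-6-oxo-3-(prop-1-en-2-yl)heptanal
Product: 4 (1R,2S,4S)-1-methyl-4-(prop-1-en-2-yl)cyclohexane-1,2-diol
Conditions: SmI2 (2.2 equiv), t-BuOH (2 equiv), THF, −78 °C to rt, slow addition of 3
Reagents that add atoms: none
Why: Electron transfer from divalent samarium to the aldehyde gives a samarium-bound ketyl whose carbon adds to the ketone carbonyl held on the same oxophilic trivalent samarium center, and a second electron gives the cyclic samarium diolate that is protonated on work-up (ketyl pinacol coupling, an umpolung union of two carbonyl carbons). The closest known reaction type is the samarium diiodide pinacol cyclization of 1,5- and 1,6-dicarbonyl compounds to cis-cycloalkane-1,2-diols. The six-membered ring closes in a 6-exo-trig mode by attack of the ketyl carbon C1 of 3 on the C6 carbonyl. The two new stereocenters should be cis to each other because both oxygens bridge one samarium (one axial, one equatorial); in the chair transition state the isopropenyl and methyl groups sit equatorial, so the tertiary oxygen is axial and the secondary oxygen equatorial, both cis to the isopropenyl group, under control of the existing C3 stereocenter of 3. The step needs chemoselectivity for the two carbonyls over the isopropenyl group and cyclization over dimerization; these are secured by working without HMPA (unactivated alkenes stay inert), by the faster reduction of the aldehyde and by slow addition at high dilution.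

**Step 3**
Reactants: 4 (1R,2S,4S)-1-methyl-4-(prop-1-en-2-yl)cyclohexane-1,2-diol
Product: 5 (2R,5S)-2-hydroxy-2-methyl-5-(prop-1-en-2-yl)cyclohexan-1-one
Conditions: IBX (2-iodoxybenzoic acid), DMSO, rt
Reagents that add atoms: none
Why: 2-Iodoxybenzoic acid oxidises the secondary alcohol of a 1,2-diol to the α-ketol without glycol cleavage and cannot touch the tertiary carbinol, so the C1 configuration from step 2 is kept (alcohol oxidation).

**Step 4**
Reactants: 5 (2R,5S)-2-hydroxy-2-methyl-5-(prop-1-en-2-yl)cyclohexan-1-one
Product: 6 (E)-2,4,6-triisopropylbenzenesulfonylhydrazone of 5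
Conditions: TrisNHNH2, cat. HCl, THF, rt
Reagents that add atoms: 2,4,6-triisopropylbenzenesulfonyl hydrazide, NNS(=O)(=O)c1c(C(C)C)cc(C(C)C)cc1C(C)C
Why: Acid-catalysed condensation should give the sulfonylhydrazone with the sulfonamide nitrogen anti to the quaternary carbon, the geometry needed for syn deprotonation at the only α-methylene in the Shapiro reaction.

**Step 5**
Reactants: 6 (E)-2,4,6-triisopropylbenzenesulfonylhydrazone of 5
Product: 8 (1R,4S)-2-bromo-1-methyl-4-(prop-1-en-2-yl)cyclohex-2-en-1-ol, via vinyllithium alkoxide 7 (not isolated)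
Conditions: n-BuLi (3.3 equiv), TMEDA, THF, −78 to 0 °C; then BrCH2CH2Br, −78 °C to rt
Reagents that add atoms: 1,2-dibromoethane, BrCCBr
Why: Shapiro reaction: the polyanion loses sulfinate and dinitrogen to give the vinyllithium regiospecifically (only C6 of 5 bears α-hydrogens), and bromine transfer from 1,2-dibromoethane gives the vinyl bromide without touching either stereocenter.

**Step 6**
Reactants: 8 (1R,4S)-2-bromo-1-methyl-4-(prop-1-en-2-yl)cyclohex-2-en-1-ol
Product: 10 1-[(1S,4R)-3-bromo-4-hydroxy-4-methylcyclohex-2-en-1-yl]ethan-1-one, via secondary ozonide 9 (not isolated)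
Conditions: O3 (1 equiv), CH2Cl2, −78 °C; then Me2S, −78 °C to rt; crude product used directly
Reagents that add atoms: ozone, [O-][O+]=O
Why: Ozone attacks the electron-rich 1,1-disubstituted isopropenyl alkene much faster than the bromine-deactivated, hindered ring alkene, so one equivalent and reductive work-up should unmask the methyl ketone (ozonolysis).

**Step 7**
Reactants: 10 1-[(1S,4R)-3-bromo-4-hydroxy-4-methylcyclohex-2-en-1-yl]ethan-1-one
Product: 11 1-[(1S,3S,4R)-3-bromo-4-hydroxy-4-methylcyclohexyl]ethan-1-one
Conditions: Mn(dpm)3 (cat., trivalent manganese), PhSiH3, t-BuOOH, i-PrOH, rt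
Reagents that add atoms: none
Why: Metal-hydride hydrogen-atom-transfer hydrogenation: hydrogen adds to C2 to give the α-bromo radical at C3, which should take the second hydrogen axially, anti to the vicinal axial hydroxyl, so that bromine ends equatorial, cis to the hydroxyl and to the acetyl group, while the carbon–bromine bond and the ketone survive.

**Step 8**
Reactants: 11 1-[(1S,3S,4R)-3-bromo-4-hydroxy-4-methylcyclohexyl]ethan-1-one
Product: 12 (1R,2S,4S)-2-bromo-1-methyl-4-[(E)-1-(4,4,5,5-tetramethyl-1,3,2-dioxaborolan-2-yl)prop-1-en-2-yl]cyclohexan-1-ol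
Conditions: CH2(Bpin)2 (2.3 equiv), LiTMP (2.2 equiv), THF, 0 °C; then 11, −78 to 0 °C
Reagents that add atoms: bis[(pinacolato)boryl]methane, CC1(C)OB(CB2OC(C)(C)C(C)(C)O2)OC1(C)C
Why: Boron-Wittig olefination: addition of the lithiated geminal bis(boronate) to the methyl ketone and syn boron–oxygen elimination should give the trisubstituted alkenyl boronate with the remaining boryl group trans to the bulkier cyclohexyl substituent (E), at temperatures where the lithium alkoxide of the cis-bromohydrin is expected to be stable.

**Step 9**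
Reactants: 12 the alkenyl boronate; 13 (S)-linalool
Product: 14 (1R,2S,4S)-2-bromo-4-[(2E,4E,6S)-6-hydroxy-6,10-dimethylundeca-2,4,9-trien-2-yl]-1-methylcyclohexan-1-ol
Conditions: Pd(OAc)2 (10 mol %), 1,2-bis(phenylsulfinyl)ethane, 1,4-benzoquinone, AcOH, dioxane, rt
Reagents that add atoms: none
Why: Oxidative Heck coupling: transmetalation of the alkenyl boronate to divalent palladium, insertion of the terminal alkene of linalool and β-hydride elimination (possible only toward the new carbon–carbon bond, since the carbinol carbon has no hydrogen) should give the (E,E)-diene with retention of the alkenyl geometry and of the carbinol stereocenter.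

**Compound list**
1 | (4S)-1-methyl-4-(prop-1-en-2-yl)-7-oxabicyclo[4.1.0]heptane, (−)-limonene 1,2-oxide, cis/trans mixture at the epoxide | CC12CC[C@@H](CC1O2)C(C)=C | starting material
2 | (1R,2R,4S)-1-methyl-4-(prop-1-en-2-yl)cyclohexane-1,2-diol (formed in the flask) | CC(=C)[C@H]1CC[C@@](C)(O)[C@H](O)C1 | intermediate
3 | (3S)-6-oxo-3-(prop-1-en-2-yl)heptanal | CC(=C)[C@H](CC=O)CCC(C)=O | intermediate
4 | (1R,2S,4S)-1-methyl-4-(prop-1-en-2-yl)cyclohexane-1,2-diol | CC(=C)[C@H]1CC[C@@](C)(O)[C@@H](O)C1 | intermediate
5 | (2R,5S)-2-hydroxy-2-methyl-5-(prop-1-en-2-yl)cyclohexan-1-one | CC(=C)[C@H]1CC[C@@](C)(O)C(=O)C1 | intermediate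
6 | (E)-2,4,6-triisopropylbenzenesulfonylhydrazone of 5 | CC(=C)[C@H]1CC[C@@](C)(O)/C(=N/NS(=O)(=O)c2c(C(C)C)cc(C(C)C)cc2C(C)C)C1 | intermediate
7 | lithium (1R,4S)-2-lithio-1-methyl-4-(prop-1-en-2-yl)cyclohex-2-en-1-olate (formed in the flask) | CC(=C)[C@H]1CC[C@@](C)(O[Li])C([Li])=C1 | intermediate
8 | (1R,4S)-2-bromo-1-methyl-4-(prop-1-en-2-yl)cyclohex-2-en-1-ol | CC(=C)[C@H]1CC[C@@](C)(O)C(Br)=C1 | intermediate
9 | (1R,4S)-2-bromo-1-methyl-4-(3-methyl-1,2,4-trioxolan-3-yl)cyclohex-2-en-1-ol, both epimers at the trioxolane carbon (formed in the flask) | CC1(OCOO1)[C@H]2CC[C@@](C)(O)C(Br)=C2 | intermediate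
10 | 1-[(1S,4R)-3-bromo-4-hydroxy-4-methylcyclohex-2-en-1-yl]ethan-1-one | CC(=O)[C@H]1CC[C@@](C)(O)C(Br)=C1 | intermediate
11 | 1-[(1S,3S,4R)-3-bromo-4-hydroxy-4-methylcyclohexyl]ethan-1-one | CC(=O)[C@H]1CC[C@@](C)(O)[C@@H](Br)C1 | intermediate
12 | (1R,2S,4S)-2-bromo-1-methyl-4-[(E)-1-(4,4,5,5-tetramethyl-1,3,2-dioxaborolan-2-yl)prop-1-en-2-yl]cyclohexan-1-ol | CC1(C)OB(OC1(C)C)/C=C(\C)[C@H]2CC[C@@](C)(O)[C@@H](Br)C2 | intermediate
13 | (S)-(+)-linalool, (3S)-3,7-dimethylocta-1,6-dien-3-ol | CC(C)=CCC[C@](C)(O)C=C | starting material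
14 | (1R,2S,4S)-2-bromo-4-[(2E,4E,6S)-6-hydroxy-6,10-dimethylundeca-2,4,9-trien-2-yl]-1-methylcyclohexan-1-ol | CC(C)=CCC[C@](C)(O)/C=C/C=C(\C)[C@H]1CC[C@@](C)(O)[C@@H](Br)C1 | target

**Step count and risks**
Total step count: 9. Longest linear sequence: 9 steps (1 to 14); 13 enters in the last step.

Steps most likely to fail:

Step 7. The double bond may migrate into conjugation with the acetyl group (loss of the ring stereocenter next to the ketone), bromine may be lost reductively, or hydrogen may be delivered from the hydroxyl-bearing face. Fallback: the bromine-bearing center is set before the isopropenyl group is cleaved, by tin hydride mono-reduction of a geminal dibromide. From hydroxy ketone 5, hydrazine hydrate gives the hydrazone (1R,4S)-2-hydrazinylidene-1-methyl-4-(prop-1-en-2-yl)cyclohexan-1-ol F1. CuBr2 and Et3N in methanol should convert it, with loss of dinitrogen, into the geminal dibromide (1R,4S)-2,2-dibromo-1-methyl-4-(prop-1-en-2-yl)cyclohexan-1-ol F2. One equivalent of Bu3SnH with Et3B/air at −78 °C should remove one bromine, the α-bromo radical taking hydrogen anti to the axial hydroxyl, to give the bromohydrin (1R,2S,4S)-2-bromo-1-methyl-4-(prop-1-en-2-yl)cyclohexan-1-ol F3. Ozonolysis of its isopropenyl group as in step 6 returns to the route at ketone 11.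

Step 8. The lithium alkoxide next to the bromide may undergo ring contraction with loss of bromide, the ketone may enolise, or the E selectivity may erode. Fallback: the carbinol is masked so that no alkoxide can form. From ketone 11, N-(trimethylsilyl)imidazole gives the silyl ether 1-[(1S,3S,4R)-3-bromo-4-methyl-4-(trimethylsilyloxy)cyclohexyl]ethan-1-one F4. The boron-Wittig olefination then gives the silylated alkenyl boronate F5, and methanolysis with PPTS in MeOH returns to the route at alkenyl boronate 12.

Step 9. Transmetalation of the hindered alkenyl boronate may be slow, and the tertiary dienyl carbinol may ionise in the acidic medium. Fallback: the coupling is run as a zerovalent-palladium Heck reaction of a vinyl iodide under weakly basic conditions. From alkenyl boronate 12, N-iodosuccinimide in acetonitrile gives, with retention of geometry, the vinyl iodide (1R,2S,4S)-2-bromo-4-[(E)-1-iodoprop-1-en-2-yl]-1-methylcyclohexan-1-ol F6. Coupling of F6 with linalool 13 (Pd(OAc)2, Bu4NCl, NaHCO3, DMF, 40 °C) returns to the route at target 14.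

**Further compounds**
F1 | step 7 | (1R,4S)-2-hydrazinylidene-1-methyl-4-(prop-1-en-2-yl)cyclohexan-1-ol | CC(=C)[C@H]1CC[C@@](C)(O)/C(=N/N)C1
F2 | step 7 | (1R,4S)-2,2-dibromo-1-methyl-4-(prop-1-en-2-yl)cyclohexan-1-ol | CC(=C)[C@H]1CC[C@@](C)(O)C(Br)(Br)C1
F3 | step 7 | (1R,2S,4S)-2-bromo-1-methyl-4-(prop-1-en-2-yl)cyclohexan-1-ol | CC(=C)[C@H]1CC[C@@](C)(O)[C@@H](Br)C1
F4 | step 8 | 1-[(1S,3S,4R)-3-bromo-4-methyl-4-(trimethylsilyloxy)cyclohexyl]ethan-1-one | CC(=O)[C@H]1CC[C@@](C)(O[Si](C)(C)C)[C@@H](Br)C1
F5 | step 8 | 2-[(E)-2-[(1S,3S,4R)-3-bromo-4-methyl-4-(trimethylsilyloxy)cyclohexyl]prop-1-en-1-yl]-4,4,5,5-tetramethyl-1,3,2-dioxaborolane | CC1(C)OB(OC1(C)C)/C=C(\C)[C@H]2CC[C@@](C)(O[Si](C)(C)C)[C@@H](Br)C2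
F6 | step 9 | (1R,2S,4S)-2-bromo-4-[(E)-1-iodoprop-1-en-2-yl]-1-methylcyclohexan-1-ol | I/C=C(\C)[C@H]1CC[C@@](C)(O)[C@@H](Br)C1
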